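(The readings are calculated with constants of no real substance, and the scatter is random.)

Two questions stand on this flask, and the south-west run, which is this very flask followed so far, speaks to the second and not to the first, since it shows no chain count.

all flasks: free monomer 0.10 M

| charge | protic impurity | initiator | remark | time |
|---|---|---|---|---|
| south-west | 2 mM | 3 mM | the very flask that is asked about, followed so far |  |
| flask | 2.00 mM | 3.0 mM |  | 1.0 h |

south-west run (percent of the free monomer charged)

| time / min | monomer in chains / % | free monomer / % |
|---|---|---|
| 5.00 | 12.4 | 87.5 |
| 10.0 | 18.0 | 77.8 |
| 15.0 | 26.5 | 70.8 |
| 20.0 | 33.9 | 63.3 |
| 25.0 | 40.9 | 58.6 |
| 30.0 | 45.9 | 52.5 |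

(standard deviation of a reading: 1 percentage point)

- average number of monomer units in a chain (living and dead chains, two that joined counted as one) at 1.0 h
- part of the free monomer that has reacted at 1.0 h

- the average divides the monomer in chains by the number of chains, living and dead together; two radicals that join make one chain
- the numbers in the tables scatter by 1 percentage point (one standard deviation)
- the earlier runs do not show the number of chains; that part of a forecast is a guess

We start from the end state. The two columns add to 98.4% at 30.0 min, and the protic impurity's charge is 2.00% of the free monomer's, so we expect chains to receive what the impurity does not take, one for one.

For the approach we use two extreme versions of the flask, both with steady radicals, so that free monomer falls pseudo-first-order. In the first, the impurity takes nothing, and the last reading carried forward gives 72.4% reacted. In the second, the impurity takes its whole share at once. The quantity we carry is then the first-order constant of the free monomer, the logarithm of what stood after the impurity over what stands at the last reading, per unit time: 0.0208 min⁻¹, read with the scatter of 1 percentage point. It gives 71.9% reacted. The impurity's real pace lies between nothing and at once, so we expect a value between these two.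

The forecast says 69% (64% to 74%), less than both our figures, from a curve for “active centres lost by pairwise joining”, and an average of 70 (24 to 95), which it calls a guess.

The flask gives 72.0% reacted and an average of 106.

    initiator → 2 initiating radical (k = 6.90 × 10⁻⁵ s⁻¹)
    free monomer + initiating radical → growing radical + monomer in chains (k = 2.90 × 10⁵ M⁻¹ s⁻¹)
    free monomer + growing radical → monomer in chains + growing radical, rate k3*[growing radical]*[free monomer] (k = 1400 M⁻¹ s⁻¹)
    2 growing radical → dead chain (k = 3.10 × 10⁶ M⁻¹ s⁻¹)
    protic impurity + free monomer → quenched substrate (k = 0.160 M⁻¹ s⁻¹)

The constant leaves 28.1% of the free monomer at the hour, and the flask holds 28.0%. The average lies above the forecast's range through two things acting together: the impurity wears away, and with it held the average is 72.9; and the reading comes at the hour, while at 10.0 h it is 45.4.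

With steady radicals, made in proportion to initiator and lost in pairs, the constant goes with the square root of the initiator, other charges fixed. For the neighbour flask with 0.012 M of initiator we reckon 0.0416 min⁻¹, hence 91.9% reacted; that flask gave 93.5%.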